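**Retrosynthetic overview**
- The route rests on lactone carbons C3 and C4. C3 (α to C2=O) carries the CH2 of central ring B and C4 (β) carries the CH2 of guaiacyl ring A, trans to each other. They are the α and β carbons of a furan-2(5H)-one, so the C4–C(benzylic) and C3–CH2(benzylic) bonds are cut back to butenolide 4, the lithiated form of dithiane 6 and benzylic bromide 23, joined in one pot with no ring closure.
- C5 of 4 is a (+)-menthyl acetal. It directs both new stereocenters and later becomes the lactone OCH2 (NaBH4/KOH, then acid), which leaves C2=O next to the ring B benzyl.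
- The labile α-aryl-β-hydroxy ketone on ring B is carried as a syn-1,3-diol acetonide made by an Evans syn-aldol (ring B arylacetyl imide + aldehyde 5). The ketone is unveiled last by selective benzylic oxidation, followed by hydrogenolysis.
- Ring order: the lactone ring comes first (steps 1–2, from furfural); the dithiane (step 3) and 1,3-dioxane (step 12) rings are temporary; the lactone is reopened and reclosed in step 17. The three benzene rings are bought (5, 7).

Key step: step 15

Remark: lactone atoms are numbered O1, C2 (C=O), C3, C4, C5; ring A is the guaiacyl ring on C4–CH2, ring B the central ring on C3–CH2, ring C the aryl ketone ring. Compounds 5 and 7 are taken as purchased. The (5S) epimer of 4 is assumed to be the crystalline one, by mirror-image analogy with the (−)-menthol series.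

**Step 1**
Reactants: 1 furfural
Product: 2 5-hydroxyfuran-2(5H)-one (racemic)
Conditions: O2, hν (visible), rose bengal (cat., C20H2Cl4I4Na2O5), MeOH, rt
Reagents that add atoms: dioxygen, O=O
Why: Sensitized photooxygenation, in which singlet oxygen adds [4+2] to the furan and the endoperoxide fragments in methanol with loss of the formyl carbon as methyl formate, a known route to this hydroxybutenolide.

**Step 2**
Reactants: 2 5-hydroxyfuran-2(5H)-one; 3 (+)-menthol, (1S,2R,5S)
Product: 4 (5S)-5-[(1S,2R,5S)-menthyloxy]furan-2(5H)-one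
Conditions: p-TsOH·H2O (cat.), toluene, reflux (Dean–Stark); crystallization from petroleum ether, mother liquor re-equilibrated with acid
Reagents that add atoms: none
Why: Acid-catalysed acetalization of the cyclic hemiacetal; the two C5 epimers interconvert under acid and the (5S) epimer should crystallize, so C5 is set by crystallization-driven epimer enrichment.

**Step 3**
Reactants: 5 4-(benzyloxy)-3-methoxybenzaldehyde
Product: 6 2-[4-(benzyloxy)-3-methoxyphenyl]-1,3-dithiane
Conditions: propane-1,3-dithiol, I2 (cat.), CH2Cl2, rt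
Reagents that add atoms: propane-1,3-dithiol, SCCCS
Why: Iodine-catalysed thioacetalization of an aromatic aldehyde, mild enough to leave the aryl benzyl ether untouched.

**Step 4**
Reactants: 7 methyl vanillate
Product: 8 methyl 4-(allyloxy)-3-methoxybenzoate
Conditions: allyl bromide, K2CO3, acetone, reflux
Reagents that add atoms: allyl bromide, C=CCBr
Why: Williamson ether synthesis on the phenoxide.

**Step 5**
Reactants: 8 methyl 4-(allyloxy)-3-methoxybenzoate
Product: 9 methyl 3-allyl-4-hydroxy-5-methoxybenzoate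
Conditions: N,N-diethylaniline, 200 °C
Reagents that add atoms: none
Why: Aromatic Claisen rearrangement ([3,3]-sigmatropic shift, then tautomerization) to the only free ortho position, which places the future side-chain carbon ortho to the phenol and meta to the ester.

**Step 6**
Reactants: 9 methyl 3-allyl-4-hydroxy-5-methoxybenzoate
Product: 10 methyl 3-allyl-4-(benzyloxy)-5-methoxybenzoate
Conditions: BnBr, K2CO3, DMF, 60 °C
Reagents that add atoms: benzyl bromide, BrCc1ccccc1
Why: Williamson benzylation of the hindered phenol in a dipolar aprotic solvent.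

**Step 7**
Reactants: 10 methyl 3-allyl-4-(benzyloxy)-5-methoxybenzoate
Product: 12 methyl 4-(benzyloxy)-3-methoxy-5-(2-oxoethyl)benzoate, via secondary ozonide 11 (not isolated)
Conditions: O3, CH2Cl2, −78 °C (Sudan red 7B endpoint); PPh3, −78 °C → rt
Reagents that add atoms: ozone, [O-][O+]=O
Why: Ozonolysis of the terminal alkene with reductive work-up; the indicator endpoint protects the ester-deactivated arene and the benzyl ether.

**Step 8**
Reactants: 12 methyl 4-(benzyloxy)-3-methoxy-5-(2-oxoethyl)benzoate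
Product: 13 2-[2-(benzyloxy)-3-methoxy-5-(methoxycarbonyl)phenyl]acetic acid
Conditions: NaClO2, NaH2PO4, 2-methylbut-2-ene, t-BuOH/H2O, 0 °C → rt
Reagents that add atoms: sodium chlorite, [Na+].[O-]Cl=O
Why: Pinnick oxidation of the arylacetaldehyde, with the alkene scavenging hypochlorous acid so that the electron-rich ring is not chlorinated.

**Step 9**
Reactants: 13 2-[2-(benzyloxy)-3-methoxy-5-(methoxycarbonyl)phenyl]acetic acid; 14 (R)-4-benzyloxazolidin-2-one
Product: 16 (R)-4-benzyl-3-{2-[2-(benzyloxy)-3-methoxy-5-(methoxycarbonyl)phenyl]acetyl}oxazolidin-2-one, via mixed pivalic anhydride 15 (not isolated)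
Conditions: PivCl, Et3N, THF, −20 °C; then LiCl, 14, −20 °C → rt
Reagents that add atoms: none
Why: N-acylation of the oxazolidinone through the mixed pivalic anhydride (LiCl-promoted), a standard way to make arylacetyl imides.

**Step 10**
Reactants: 16 the ring B arylacetyl imide; 5 4-(benzyloxy)-3-methoxybenzaldehyde
Product: 19 (R)-4-benzyl-3-{(2R,3R)-2-[2-(benzyloxy)-3-methoxy-5-(methoxycarbonyl)phenyl]-3-[4-(benzyloxy)-3-methoxyphenyl]-3-hydroxypropanoyl}oxazolidin-2-one, via Z-boron enolate 17 (not isolated), via boron aldolate 18 (not isolated)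
Conditions: Bu2BOTf, i-Pr2NEt, CH2Cl2, −78 → 0 °C; 5, −78 → 0 °C; pH 7 buffer, MeOH, 30% H2O2, 0 °C
Reagents that add atoms: none
Why: Evans syn-aldol, in which the Z-boron enolate reacts through a chair Zimmerman–Traxler transition state on the face away from the auxiliary benzyl group, setting the aryl-bearing carbon (R) and the carbinol carbon (R) syn to each other.

**Step 11**
Reactants: 19 the syn-aldol imide
Product: 20 methyl 4-(benzyloxy)-3-{(1R,2S)-1-[4-(benzyloxy)-3-methoxyphenyl]-1,3-dihydroxypropan-2-yl}-5-methoxybenzoate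
Conditions: LiBH4, MeOH (1 equiv), THF, 0 °C
Reagents that add atoms: none
Why: Reductive cleavage of the imide by LiBH4, whose activated carbonyl is reduced much faster at 0 °C than the electron-rich aryl methyl ester; both stereocenters are untouched (the descriptor of the aryl-bearing carbon changes to S only through CIP priorities).

**Step 12**
Reactants: 20 the 1,3-diol
Product: 21 methyl 4-(benzyloxy)-3-{(4R,5S)-4-[4-(benzyloxy)-3-methoxyphenyl]-2,2-dimethyl-1,3-dioxan-5-yl}-5-methoxybenzoate
Conditions: 2,2-dimethoxypropane, pyridinium p-toluenesulfonate (cat.), CH2Cl2, rt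
Reagents that add atoms: 2,2-dimethoxypropane, COC(C)(C)OC
Why: Acid-catalysed transketalization of the 1,3-diol to the six-membered acetonide under a weak acid that should not ionize the electron-rich benzylic carbinol.

**Step 13**
Reactants: 21 the acetonide ester
Product: 22 {4-(benzyloxy)-3-[(4R,5S)-4-[4-(benzyloxy)-3-methoxyphenyl]-2,2-dimethyl-1,3-dioxan-5-yl]-5-methoxyphenyl}methanol
Conditions: LiAlH4, THF, 0 °C; aqueous NaOH work-up
Reagents that add atoms: none
Why: Hydride reduction of the aryl ester to the benzylic alcohol; acetonide and benzyl ethers are inert to LiAlH4.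

**Step 14**
Reactants: 22 the benzylic alcohol
Product: 23 (4R,5S)-5-[2-(benzyloxy)-5-(bromomethyl)-3-methoxyphenyl]-4-[4-(benzyloxy)-3-methoxyphenyl]-2,2-dimethyl-1,3-dioxane
Conditions: CBr4, PPh3, CH2Cl2, 0 °C; used at once
Reagents that add atoms: carbon tetrabromide, BrC(Br)(Br)Br
Why: Appel bromination (SN2 on the alkoxyphosphonium ion) under near-neutral conditions that spare the acid-labile acetonide.

**Step 15**
Reactants: 6 2-[4-(benzyloxy)-3-methoxyphenyl]-1,3-dithiane; 4 (5S)-5-menthyloxyfuran-2(5H)-one; 23 the ring B benzylic bromide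
Product: 26 (3S,4S,5S)-3-{4-(benzyloxy)-3-[(4R,5S)-4-[4-(benzyloxy)-3-methoxyphenyl]-2,2-dimethyl-1,3-dioxan-5-yl]-5-methoxybenzyl}-4-{2-[4-(benzyloxy)-3-methoxyphenyl]-1,3-dithian-2-yl}-5-[(1S,2R,5S)-menthyloxy]dihydrofuran-2(3H)-one, via lithiated dithiane 24 (not isolated), via lithium enolate 25 (not isolated)
Conditions: n-BuLi, THF, −78 → −20 °C; 4, −78 °C; 23, DMPU, −78 °C → rt
Reagents that add atoms: none
Why: n-BuLi deprotonates C2 of dithiane 6 to the sulfur-stabilized benzylic carbanion 24, which adds in a Michael sense to C4 of butenolide 4 to give lithium enolate 25, and 25 is C-alkylated at C3 by benzylic bromide 23 in an SN2 step; the closest known reaction type is the tandem conjugate addition–enolate alkylation of lithiated 2-aryl-1,3-dithianes with 5-alkoxyfuran-2(5H)-ones and benzylic halides. No ring is closed: the lactone ring of 4 is kept and only the C4–C(dithiane) and C3–CH2(ring B) bonds are formed. C4 (S) is controlled by the C5 menthyloxy group, which blocks its own face of the planar butenolide so that 24 enters anti to it. C3 (S) is controlled by the new, bulky dithianyl group on C4, which sends the bromide to the opposite face and gives the 3,4-trans-4,5-trans lactone. The step needs 1,4- over 1,2-addition, secured by the soft, delocalized 2-aryl dithiane anion, and C-monoalkylation, secured by the lithium enolate, by the unhindered and activated ArCH2Br (its CH2 sits between two ring hydrogens) and by the absence of acidic or base-labile groups in 23.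

**Step 16**
Reactants: 26 the dithiane lactone
Product: 27 (3S,4S,5S)-3-{4-(benzyloxy)-3-[(4R,5S)-4-[4-(benzyloxy)-3-methoxyphenyl]-2,2-dimethyl-1,3-dioxan-5-yl]-5-methoxybenzyl}-4-[4-(benzyloxy)-3-methoxybenzyl]-5-[(1S,2R,5S)-menthyloxy]dihydrofuran-2(3H)-one
Conditions: NiCl2·6H2O, NaBH4, MeOH/THF, 0 °C → rt
Reagents that add atoms: none
Why: Reductive desulfurization of the dithioketal by nickel boride made in the flask, which is milder than Raney nickel, so that aryl benzyl ethers, acetonide and the lactone acetal should survive.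

**Step 17**
Reactants: 27 the menthyl acetal lactone
Product: 30 (3S,4S)-3-{4-(benzyloxy)-3-[(1R,2S)-1-[4-(benzyloxy)-3-methoxyphenyl]-1,3-dihydroxypropan-2-yl]-5-methoxybenzyl}-4-[4-(benzyloxy)-3-methoxybenzyl]dihydrofuran-2(3H)-one, via potassium hydroxy carboxylate 28 (not isolated), via lactone acetonide 29 (not isolated)
Conditions: NaBH4, KOH, EtOH/THF/H2O, rt; then 2 M HCl to pH 1, THF, rt
Reagents that add atoms: potassium hydroxide, [K+].[OH-] (its oxygen enters the carboxylate of 28 and can stay in the lactone C2(=O)–O unit)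
Why: Saponification opens the acylal lactone, the hemiacetal loses menthoxide to an aldehyde that NaBH4 reduces at once to the C5 alcohol (so C4 should not epimerize), acidification recloses the γ-lactone by 5-exo-trig lactonization with C2 still the carbonyl, and the same aqueous acid hydrolyses the acetonide.

**Step 18**
Reactants: 30 the lactone diol
Product: 31 (3S,4S)-3-{4-(benzyloxy)-3-[(2S)-1-[4-(benzyloxy)-3-methoxyphenyl]-3-hydroxy-1-oxopropan-2-yl]-5-methoxybenzyl}-4-[4-(benzyloxy)-3-methoxybenzyl]dihydrofuran-2(3H)-one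
Conditions: DDQ (1.2 equiv), 1,4-dioxane, rt
Reagents that add atoms: none
Why: DDQ dehydrogenation of an electron-rich secondary benzylic alcohol (hydride abstraction para to the benzyloxy group, assisted by the carbinol oxygen), which should be much faster than attack at the primary alcohol or at the ArCH2 groups that lack an α-oxygen, in a neutral medium that should not epimerize the adjacent (S) center.

**Step 19**
Reactants: 31 the tribenzyl ketone
Product: 32 (3S,4S)-3-{4-hydroxy-3-[(2S)-3-hydroxy-1-(4-hydroxy-3-methoxyphenyl)-1-oxopropan-2-yl]-5-methoxybenzyl}-4-(4-hydroxy-3-methoxybenzyl)dihydrofuran-2(3H)-one (CNP0281222.1)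
Conditions: H2 (1 atm), 10% Pd/C, EtOAc/EtOH, rt, stopped at full debenzylation
Reagents that add atoms: none
Why: Catalytic hydrogenolysis of the three aryl benzyl ethers, which should be faster than reduction of the electron-rich aryl ketone, under neutral conditions that protect the base-labile α-aryl-β-hydroxy ketone stereocenter.

**Compound list**
1 | furfural | O=Cc1ccco1 | starting material
2 | 5-hydroxyfuran-2(5H)-one (racemic) | O=C1C=CC(O)O1 | intermediate
3 | (+)-menthol, (1S,2R,5S) | CC(C)[C@H]1CC[C@H](C)C[C@@H]1O | starting material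
4 | (5S)-5-[(1S,2R,5S)-menthyloxy]furan-2(5H)-one | O=C1C=C[C@@H](O[C@H]2C[C@@H](C)CC[C@@H]2C(C)C)O1 | intermediate
5 | 4-(benzyloxy)-3-methoxybenzaldehyde | COc1cc(C=O)ccc1OCc1ccccc1 | starting material
6 | 2-[4-(benzyloxy)-3-methoxyphenyl]-1,3-dithiane | COc1cc(C2SCCCS2)ccc1OCc1ccccc1 | intermediate
7 | methyl vanillate | COC(=O)c1ccc(O)c(OC)c1 | starting material
8 | methyl 4-(allyloxy)-3-methoxybenzoate | COC(=O)c1ccc(OCC=C)c(OC)c1 | intermediate
9 | methyl 3-allyl-4-hydroxy-5-methoxybenzoate | COC(=O)c1cc(CC=C)c(O)c(OC)c1 | intermediate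
10 | methyl 3-allyl-4-(benzyloxy)-5-methoxybenzoate | COC(=O)c1cc(CC=C)c(OCc2ccccc2)c(OC)c1 | intermediate
11 | secondary ozonide of 10, methyl 4-(benzyloxy)-3-methoxy-5-[(1,2,4-trioxolan-3-yl)methyl]benzoate | COC(=O)c1cc(CC2OCOO2)c(OCc2ccccc2)c(OC)c1 | intermediate
12 | methyl 4-(benzyloxy)-3-methoxy-5-(2-oxoethyl)benzoate | COC(=O)c1cc(CC=O)c(OCc2ccccc2)c(OC)c1 | intermediate
13 | 2-[2-(benzyloxy)-3-methoxy-5-(methoxycarbonyl)phenyl]acetic acid | COC(=O)c1cc(CC(=O)O)c(OCc2ccccc2)c(OC)c1 | intermediate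
14 | (R)-4-benzyloxazolidin-2-one | O=C1N[C@H](Cc2ccccc2)CO1 | starting material
15 | mixed anhydride of 13 with pivalic acid | COC(=O)c1cc(CC(=O)OC(=O)C(C)(C)C)c(OCc2ccccc2)c(OC)c1 | intermediate
16 | (R)-4-benzyl-3-{2-[2-(benzyloxy)-3-methoxy-5-(methoxycarbonyl)phenyl]acetyl}oxazolidin-2-one | COC(=O)c1cc(CC(=O)N2[C@H](Cc3ccccc3)COC2=O)c(OCc2ccccc2)c(OC)c1 | intermediate
17 | Z-dibutylboron enolate of 16 | COC(=O)c1cc(/C=C(\OB(CCCC)CCCC)N2[C@H](Cc3ccccc3)COC2=O)c(OCc2ccccc2)c(OC)c1 | intermediate
18 | dibutylboron aldolate of 19 | COC(=O)c1cc([C@@H](C(=O)N2[C@H](Cc3ccccc3)COC2=O)[C@@H](OB(CCCC)CCCC)c2ccc(OCc3ccccc3)c(OC)c2)c(OCc2ccccc2)c(OC)c1 | intermediate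
19 | (2R,3R)-syn-aldol imide | COC(=O)c1cc([C@@H](C(=O)N2[C@H](Cc3ccccc3)COC2=O)[C@@H](O)c2ccc(OCc3ccccc3)c(OC)c2)c(OCc2ccccc2)c(OC)c1 | intermediate
20 | (1R,2S)-1,3-diol ester | COC(=O)c1cc([C@@H](CO)[C@@H](O)c2ccc(OCc3ccccc3)c(OC)c2)c(OCc2ccccc2)c(OC)c1 | intermediate
21 | (4R,5S)-acetonide ester | COC(=O)c1cc([C@@H]2[C@@H](OC(C)(C)OC2)c2ccc(OCc3ccccc3)c(OC)c2)c(OCc2ccccc2)c(OC)c1 | intermediate
22 | (4R,5S)-acetonide benzylic alcohol | OCc1cc([C@@H]2[C@@H](OC(C)(C)OC2)c2ccc(OCc3ccccc3)c(OC)c2)c(OCc2ccccc2)c(OC)c1 | intermediate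
23 | (4R,5S)-acetonide benzylic bromide | BrCc1cc([C@@H]2[C@@H](OC(C)(C)OC2)c2ccc(OCc3ccccc3)c(OC)c2)c(OCc2ccccc2)c(OC)c1 | intermediate
24 | 2-lithio-2-[4-(benzyloxy)-3-methoxyphenyl]-1,3-dithiane | COc1cc(C2([Li])SCCCS2)ccc1OCc1ccccc1 | intermediate
25 | lithium enolate of the (4S,5S) conjugate adduct | COc1cc(C2(SCCCS2)[C@H]2C=C(O[Li])O[C@@H]2O[C@H]2C[C@@H](C)CC[C@@H]2C(C)C)ccc1OCc1ccccc1 | intermediate
26 | (3S,4S,5S)-3-(ring B benzyl)-4-(2-aryl-1,3-dithian-2-yl)-5-menthyloxy lactone | COc1cc(C2(SCCCS2)[C@@H]3[C@@H](O[C@H]4C[C@@H](C)CC[C@@H]4C(C)C)OC(=O)[C@H]3Cc3cc(OC)c(OCc4ccccc4)c([C@@H]4[C@@H](OC(C)(C)OC4)c4ccc(OCc5ccccc5)c(OC)c4)c3)ccc1OCc1ccccc1 | intermediate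
27 | (3S,4S,5S)-3,4-dibenzyl-5-menthyloxy lactone | COc1cc(C[C@@H]2[C@@H](O[C@H]3C[C@@H](C)CC[C@@H]3C(C)C)OC(=O)[C@H]2Cc2cc(OC)c(OCc3ccccc3)c([C@@H]3[C@@H](OC(C)(C)OC3)c3ccc(OCc4ccccc4)c(OC)c3)c2)ccc1OCc1ccccc1 | intermediate
28 | potassium (2S,3S)-2-(ring B benzyl)-3-[4-(benzyloxy)-3-methoxybenzyl]-4-hydroxybutanoate (acetonide intact) | COc1cc(C[C@H](CO)[C@H](Cc2cc(OC)c(OCc3ccccc3)c([C@@H]3[C@@H](OC(C)(C)OC3)c3ccc(OCc4ccccc4)c(OC)c3)c2)C(=O)[O-])ccc1OCc1ccccc1.[K+] | intermediate
29 | (3S,4S)-lactone acetonide | COc1cc(C[C@@H]2COC(=O)[C@H]2Cc2cc(OC)c(OCc3ccccc3)c([C@@H]3[C@@H](OC(C)(C)OC3)c3ccc(OCc4ccccc4)c(OC)c3)c2)ccc1OCc1ccccc1 | intermediate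
30 | (3S,4S)-lactone (1R,2S)-diol | COc1cc(C[C@@H]2COC(=O)[C@H]2Cc2cc(OC)c(OCc3ccccc3)c([C@@H](CO)[C@@H](O)c3ccc(OCc4ccccc4)c(OC)c3)c2)ccc1OCc1ccccc1 | intermediate
31 | (3S,4S)-lactone (2S)-β-hydroxy ketone, tribenzyl ether | COc1cc(C[C@@H]2COC(=O)[C@H]2Cc2cc(OC)c(OCc3ccccc3)c([C@@H](CO)C(=O)c3ccc(OCc4ccccc4)c(OC)c3)c2)ccc1OCc1ccccc1 | intermediate
32 | CNP0281222.1 | COc1cc(C[C@@H]2COC(=O)[C@H]2Cc2cc(OC)c(O)c([C@@H](CO)C(=O)c3ccc(O)c(OC)c3)c2)ccc1O | target

**Totals**
Total step count: 19. Longest linear sequence: 16 steps (7 → 32, steps 4–19).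

**Steps most likely to fail**

Step 15 (key step). The hindered enolate 25 may alkylate slowly with the large, ionization-prone bromide 23, so that proton transfer to the enolate and decay of the bromide outrun C–C bond formation. The fallback replaces alkylation by aldol trapping and deoxygenation. It sets out from alcohol 22, which is oxidized with MnO2 (CH2Cl2, rt) to the ring B benzaldehyde F1. Enolate 25, made as in step 15, is trapped at −78 °C with this more electrophilic aldehyde to give the trans-3-(α-hydroxybenzyl) lactone F2 (both carbinol epimers are carried on). PhOC(S)Cl, pyridine and 4-(dimethylamino)pyridine give the phenyl thionocarbonate F3. Barton–McCombie deoxygenation (Bu3SnH, azobisisobutyronitrile, toluene, 80 °C) then removes the benzylic oxygen and comes back to the route at 26.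

Step 18. DDQ may also abstract hydride at the two ArCH2 groups of the dibenzyl lactone, followed by cyclization onto the neighbouring arene, or the β-hydroxy ketone may lose water or formaldehyde in the presence of the acidic hydroquinone. The fallback is a protect–oxidize–deprotect sequence from 30. The primary alcohol is silylated selectively (TBSCl, imidazole, CH2Cl2, 0 °C) to the mono-silyl ether F4. The remaining secondary alcohol is oxidized with Dess–Martin periodinane/NaHCO3 to the silyloxy ketone F5. HF·pyridine (THF, 0 °C) removes the silyl group under acidic, non-epimerizing conditions and comes back at 31.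

Step 19. The aryl ketone may be over-reduced on palladium while the doubly ortho-substituted ring B benzyl ether is cleaved slowly. The fallback is a non-reductive debenzylation from 31: BCl3 with pentamethylbenzene as cation scavenger (CH2Cl2, −78 °C) cleaves the three aryl benzyl ethers without hydrogen and gives 32 directly. It makes no new compound (F0).

**Further compounds**
F1 | step 15 | 4-(benzyloxy)-3-[(4R,5S)-4-[4-(benzyloxy)-3-methoxyphenyl]-2,2-dimethyl-1,3-dioxan-5-yl]-5-methoxybenzaldehyde | O=Cc1cc([C@@H]2[C@@H](OC(C)(C)OC2)c2ccc(OCc3ccccc3)c(OC)c2)c(OCc2ccccc2)c(OC)c1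
F2 | step 15 | trans-3-[aryl(hydroxy)methyl] analogue of 26 (carbinol epimers) | COc1cc(C2(SCCCS2)[C@@H]3[C@@H](O[C@H]4C[C@@H](C)CC[C@@H]4C(C)C)OC(=O)[C@H]3C(O)c3cc(OC)c(OCc4ccccc4)c([C@@H]4[C@@H](OC(C)(C)OC4)c4ccc(OCc5ccccc5)c(OC)c4)c3)ccc1OCc1ccccc1
F3 | step 15 | O-phenyl thionocarbonate of F2 | COc1cc(C2(SCCCS2)[C@@H]3[C@@H](O[C@H]4C[C@@H](C)CC[C@@H]4C(C)C)OC(=O)[C@H]3C(OC(=S)Oc3ccccc3)c3cc(OC)c(OCc4ccccc4)c([C@@H]4[C@@H](OC(C)(C)OC4)c4ccc(OCc5ccccc5)c(OC)c4)c3)ccc1OCc1ccccc1
F4 | step 18 | primary tert-butyldimethylsilyl ether of 30 | COc1cc(C[C@@H]2COC(=O)[C@H]2Cc2cc(OC)c(OCc3ccccc3)c([C@@H](CO[Si](C)(C)C(C)(C)C)[C@@H](O)c3ccc(OCc4ccccc4)c(OC)c3)c2)ccc1OCc1ccccc1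
F5 | step 18 | primary tert-butyldimethylsilyl ether of 31 | COc1cc(C[C@@H]2COC(=O)[C@H]2Cc2cc(OC)c(OCc3ccccc3)c([C@@H](CO[Si](C)(C)C(C)(C)C)C(=O)c3ccc(OCc4ccccc4)c(OC)c3)c2)ccc1OCc1ccccc1
F0 | step 19 | none | none
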